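**Strategy.** The route rests on cutting C1–C5 and C1–C10 of the daucane core. In the seven-membered ring (C1, C5–C10) the methyl-bearing C8 lies 1,4 and the oxygenated C6 lies 1,2 to the fusion carbon C5, so this ring is a 2-methoxy-4-methylphenyl ring with the quaternary carbon C1 inserted. An intramolecular Buchner reaction of an α-methyl diazoketone performs this insertion in one operation: it closes the cyclopentanone and the cycloheptatriene and sets the C1 quaternary centre under control of C4. The precursor is a (5R)-configured tertiary benzylic triethylsilyl ether bearing the aryl ring, the isopropyl group and a CH2C(O)C(N2)CH3 arm. Afterwards the C2 ketone is deleted and the triene is turned into the C6 and C10 esters.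

Key step: step 6

Assumption 1: daucane numbering is used for all bicyclic compounds (C1 and C5 fusion carbons, angular methyl on C1, isopropyl on C4, ring methyl on C8); β is the face of the C1 methyl group, α the opposite face.
Assumption 2: (R,R)-iPr-DuPHOS is taken to deliver the (3R)-alcohol in step 2; if the sense of induction is the opposite, the (S,S)-ligand is used.

**Route**

Step 1
Reactants: 1 1-bromo-2-methoxy-4-methylbenzene; 2 N-methoxy-N-methylisobutyramide
Product: 5 1-(2-methoxy-4-methylphenyl)-2-methylpropan-1-one, via aryllithium 3 (not isolated), via lithium hemiaminal 4 (not isolated)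
Conditions: n-BuLi, THF, −78 °C; then 2, −78 → 0 °C; aq NH4Cl
Reagents that add atoms: none
Why: Bromine–lithium exchange gives the aryllithium at a defined ring position, and the Weinreb ketone synthesis stops at the chelated tetrahedral adduct, so no tertiary alcohol from double addition can form.

Step 2
Reactants: 5 1-(2-methoxy-4-methylphenyl)-2-methylpropan-1-one; 6 allylboronic acid pinacol ester
Product: 8 (3R)-3-(2-methoxy-4-methylphenyl)-2-methylhex-5-en-3-ol, via pinacol boryl ether 7 (not isolated)
Conditions: CuF2·2H2O (3 mol %), (R,R)-iPr-DuPHOS (6 mol %), La(OiPr)3 (4.5 mol %), DMF, −40 °C; aqueous work-up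
Reagents that add atoms: none
Why: Copper-catalysed enantioselective allylboration of a ketone: a bisphosphine-bound allylcopper adds through a cyclic six-membered transition state in which the ligand selects the carbonyl face, setting the carbinol centre (later C4) as R, while the lanthanum alkoxide speeds boron-to-copper transmetalation.

Step 3
Reactants: 8 (3R)-3-(2-methoxy-4-methylphenyl)-2-methylhex-5-en-3-ol
Product: 9 triethyl{[(3R)-3-(2-methoxy-4-methylphenyl)-2-methylhex-5-en-3-yl]oxy}silane
Conditions: TESOTf, 2,6-lutidine, CH2Cl2, −78 → 0 °C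
Reagents that add atoms: triethylsilyl triflate, CC[Si](CC)(CC)OS(=O)(=O)C(F)(F)F
Why: Silyl triflate–lutidine silylation copes with the hindered tertiary benzylic alcohol, and the silyl ether later blocks O–H insertion of the carbene and retro-aldol cleavage.

Step 4
Reactants: 9 triethyl{[(3R)-3-(2-methoxy-4-methylphenyl)-2-methylhex-5-en-3-yl]oxy}silane
Product: 12 (3R)-3-(2-methoxy-4-methylphenyl)-4-methyl-3-(triethylsilyloxy)pentanoic acid, via ozonide 10 (not isolated), via aldehyde 11 (not isolated)
Conditions: O3, CH2Cl2, −78 °C (stopped at first excess); PPh3, −78 °C → rt; crude aldehyde then NaClO2, NaH2PO4, 2-methyl-2-butene, t-BuOH/H2O, 0 °C → rt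
Reagents that add atoms: ozone, [O-][O+]=O; sodium chlorite, [Na+].[O-]Cl=O
Why: Ozonolysis with reductive work-up followed by Pinnick oxidation; the terminal alkene reacts with ozone far faster than the anisole ring, and the buffered chlorite step with excess hypochlorite scavenger leaves the silyl ether, the arene and the stereocentre untouched.

Step 5
Reactants: 12 (3R)-3-(2-methoxy-4-methylphenyl)-4-methyl-3-(triethylsilyloxy)pentanoic acid
Product: 14 (5R)-2-diazo-5-(2-methoxy-4-methylphenyl)-6-methyl-5-(triethylsilyloxy)heptan-3-one, via mixed anhydride 13 (not isolated)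
Conditions: i-BuOCOCl, Et3N, THF, −20 °C; then CH3CHN2 in Et2O (freshly made from N-ethyl-N-nitrosourea and aq KOH), −20 → 0 °C
Reagents that add atoms: diazoethane, CC=[N+]=[N-]
Why: Acylation of a diazoalkane by a mixed carbonic anhydride (the activation used in the Arndt–Eistert sequence) gives the α-methyl diazoketone under neutral conditions, avoiding the HCl of an acid chloride route, which would ionise the tertiary benzylic silyl ether.

Step 6
Reactants: 14 (5R)-2-diazo-5-(2-methoxy-4-methylphenyl)-6-methyl-5-(triethylsilyloxy)heptan-3-one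
Product: 16 6-methoxy-4β-(triethylsilyloxy)dauca-5,7,9-trien-2-one, via norcaradiene 15 (not isolated)
Conditions: Rh2(OAc)4 (1 mol %), CH2Cl2, reflux, slow addition of 14 at high dilution
Reagents that add atoms: none
Why: Loss of N2 at dirhodium tetraacetate gives a rhodium-bound carbene at C1 that adds across the C5–C10 bond of the arene (ipso carbon activated by ortho-OMe and para-Me) to give norcaradiene 15, which opens by disrotatory 6π electrocyclic cleavage of C5–C10 to the cycloheptatriene; this is the intramolecular Buchner reaction, established for 1-diazo-4-arylbutan-2-ones. The cyclopentanone (C1–C5) closes by carbene addition at the ipso carbon through the three-atom tether, giving a fused five-membered ring, and the seven-membered ring arises by ring expansion of the arene, not by a cyclisation. The only new stereocentre, C1, is set by C4: in the reacting conformer C3 stands perpendicular to the arene plane, the slim silyloxy group sits beside the ortho-methoxy group and the isopropyl group on the side of C10–H, so the carbene adds to the face that places the C1 methyl cis to the C4 oxygen. Site selectivity for C10 over the methoxy-bearing C6 is steric. Aromatic cycloaddition is expected to outrun 1,5 C–H insertion into the isopropyl methine, ylide formation at the hindered silyl ether and 1,2-hydride shift from the methyl group (the alkyl group least prone to migrate hydrogen); slow addition suppresses azine formation.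

Step 7
Reactants: 16 6-methoxy-4β-(triethylsilyloxy)dauca-5,7,9-trien-2-one
Product: 17 6-methoxy-4β-(triethylsilyloxy)dauca-5,7,9-trien-2-ol (C2 epimers)
Conditions: NaBH4, MeOH/THF, 0 °C
Reagents that add atoms: none
Why: Borohydride 1,2-reduction of the only carbonyl group (enol ether, triene and silyl ether are inert); the C2 carbinol forms as an epimer mixture, which is of no consequence because C2 becomes a methylene group in step 9.

Step 8
Reactants: 17 6-methoxy-4β-(triethylsilyloxy)dauca-5,7,9-trien-2-ol
Product: 19 O-[6-methoxy-4β-(triethylsilyloxy)dauca-5,7,9-trien-2-yl] S-methyl dithiocarbonate, via sodium xanthate 18 (not isolated)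
Conditions: NaHMDS, THF, −78 °C; CS2; MeI, −78 → 0 °C
Reagents that add atoms: carbon disulfide, S=C=S; iodomethane, CI
Why: Xanthate formation is the standard activation of a hindered secondary alcohol for Barton–McCombie reduction, and deprotonation at −78 °C with immediate capture by CS2 forestalls silyl migration from O4.

Step 9
Reactants: 19 O-[6-methoxy-4β-(triethylsilyloxy)dauca-5,7,9-trien-2-yl] S-methyl dithiocarbonate
Product: 20 6-methoxy-4β-(triethylsilyloxy)dauca-5,7,9-triene
Conditions: Bu3SnH, AIBN (cat.), toluene, 80 °C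
Reagents that add atoms: none
Why: Barton–McCombie radical deoxygenation; the C2 radical should take hydrogen from the stannane before it rearranges, because the C1–C2 bond is held pseudo-equatorial on the cycloheptatriene boat, near the nodal plane of the C9=C10 and C5=C6 π bonds, so 3-exo closure (1,2-vinyl shift) lacks overlap.

Step 10
Reactants: 20 6-methoxy-4β-(triethylsilyloxy)dauca-5,7,9-triene
Product: 21 4β-(triethylsilyloxy)-5αH-dauca-7,9-dien-6-one
Conditions: oxalic acid, THF/H2O, 0 °C → rt
Reagents that add atoms: water, O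
Why: Enol ether hydrolysis by C-protonation at C5 (the resulting oxocarbenium ion is conjugated with the diene), the proton entering from the convex α face of the boat-shaped triene, away from the pseudo-axial C1 methyl, to give the trans-fused 5αH ketone; C5 remains epimerisable, and this epimer, with C6 anti to the C4 isopropyl group, is expected to be the stable one.

Step 11
Reactants: 21 4β-(triethylsilyloxy)-5αH-dauca-7,9-dien-6-one
Product: 22 9α,10α-epoxy-4β-(triethylsilyloxy)-5αH-dauc-7-en-6-one
Conditions: mCPBA, NaHCO3, CH2Cl2, 0 °C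
Reagents that add atoms: 3-chloroperoxybenzoic acid, O=C(OO)c1cccc(Cl)c1
Why: Prilezhaev epoxidation at the γ,δ-double bond C9=C10, the more electron-rich alkene of the dienone, from the α face because the pseudo-axial C1 methyl of the trans-fused system shields the β face at C10; this sets C10 (and transiently C9).

Step 12
Reactants: 22 9α,10α-epoxy-4β-(triethylsilyloxy)-5αH-dauc-7-en-6-one
Product: 23 10α-hydroxy-4β-(triethylsilyloxy)-5αH-dauc-8-en-6-one
Conditions: SmI2 (2.2 equiv), THF/MeOH, −78 °C
Reagents that add atoms: none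
Why: Samarium diiodide reduction of a vinylogous epoxy ketone: two-electron reduction of the enone breaks the C9–O bond, the C8=C9 alkene forms and methanol protonates C7, giving the δ-hydroxy β,γ-unsaturated ketone with the C10–O bond, and hence the C10 configuration, untouched.

Step 13
Reactants: 23 10α-hydroxy-4β-(triethylsilyloxy)-5αH-dauc-8-en-6-one
Product: 24 10α-acetoxy-4β-(triethylsilyloxy)-5αH-dauc-8-en-6-one
Conditions: Ac2O, pyridine, DMAP (cat.), CH2Cl2, 0 °C
Reagents that add atoms: acetic anhydride, CC(=O)OC(C)=O
Why: DMAP-catalysed acetylation of the only free hydroxyl group; low temperature and a weak base keep the β,γ-double bond from moving into conjugation.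

Step 14
Reactants: 24 10α-acetoxy-4β-(triethylsilyloxy)-5αH-dauc-8-en-6-one
Product: 25 10α-acetoxy-4β-hydroxy-5αH-dauc-8-en-6-one
Conditions: HF·pyridine, pyridine, THF, 0 °C → rt
Reagents that add atoms: none
Why: Fluoride cleavage of the tertiary triethylsilyl ether under buffered, non-basic conditions leaves the acetate and the β,γ-enone intact and avoids retro-aldol cleavage of the β-hydroxy ketone.

Step 15
Reactants: 25 10α-acetoxy-4β-hydroxy-5αH-dauc-8-en-6-one
Product: 27 10α-acetoxy-5αH-dauc-8-ene-4β,6α-diol, via alkoxyborohydride 26 (not isolated)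
Conditions: Me4NBH(OAc)3, MeCN/AcOH, −30 → −20 °C
Reagents that add atoms: none
Why: Evans–Saksena reduction: the tertiary C4 hydroxyl exchanges onto boron and delivers hydride intramolecularly to the β face of the C6 carbonyl, so the new C6 hydroxyl is α and anti to O4, while acetate and alkene are inert to the triacetoxyborohydride.

Step 16
Reactants: 27 10α-acetoxy-5αH-dauc-8-ene-4β,6α-diol; 28 4-methoxybenzoyl chloride
Product: 29 10α-acetoxy-4β-hydroxy-6α-(4-methoxybenzoyloxy)-5αH-dauc-8-ene (CNP0256979.2)
Conditions: Et3N, DMAP, CH2Cl2, rt → 40 °C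
Reagents that add atoms: none
Why: DMAP-catalysed acyl transfer esterifies the secondary C6 alcohol, while the tertiary C4 alcohol is too hindered to react, so no protection is needed.

**Compound list**

1 | 1-bromo-2-methoxy-4-methylbenzene | COc1cc(C)ccc1Br | starting material
2 | N-methoxy-N-methylisobutyramide | CC(C)C(=O)N(C)OC | starting material
3 | (2-methoxy-4-methylphenyl)lithium | [Li]c1ccc(C)cc1OC | intermediate
4 | lithium 1-[methoxy(methyl)amino]-1-(2-methoxy-4-methylphenyl)-2-methylpropan-1-olate | COc1cc(C)ccc1C(O[Li])(C(C)C)N(C)OC | intermediate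
5 | 1-(2-methoxy-4-methylphenyl)-2-methylpropan-1-one | COc1cc(C)ccc1C(=O)C(C)C | intermediate
6 | allylboronic acid pinacol ester | C=CCB1OC(C)(C)C(C)(C)O1 | starting material
7 | pinacol boryl ether of alcohol 8 | C=CC[C@@](OB1OC(C)(C)C(C)(C)O1)(C(C)C)c2ccc(C)cc2OC | intermediate
8 | (3R)-3-(2-methoxy-4-methylphenyl)-2-methylhex-5-en-3-ol | C=CC[C@@](O)(C(C)C)c1ccc(C)cc1OC | intermediate
9 | triethyl{[(3R)-3-(2-methoxy-4-methylphenyl)-2-methylhex-5-en-3-yl]oxy}silane | C=CC[C@@](O[Si](CC)(CC)CC)(C(C)C)c1ccc(C)cc1OC | intermediate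
10 | 1,2,4-trioxolane (ozonide) of 9, trioxolane carbon unassigned | C1OC(C[C@@](O[Si](CC)(CC)CC)(C(C)C)c2ccc(C)cc2OC)OO1 | intermediate
11 | (3R)-3-(2-methoxy-4-methylphenyl)-4-methyl-3-(triethylsilyloxy)pentanal | O=CC[C@@](O[Si](CC)(CC)CC)(C(C)C)c1ccc(C)cc1OC | intermediate
12 | (3R)-3-(2-methoxy-4-methylphenyl)-4-methyl-3-(triethylsilyloxy)pentanoic acid | OC(=O)C[C@@](O[Si](CC)(CC)CC)(C(C)C)c1ccc(C)cc1OC | intermediate
13 | isobutyl carbonic anhydride of acid 12 | CC(C)COC(=O)OC(=O)C[C@@](O[Si](CC)(CC)CC)(C(C)C)c1ccc(C)cc1OC | intermediate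
14 | (5R)-2-diazo-5-(2-methoxy-4-methylphenyl)-6-methyl-5-(triethylsilyloxy)heptan-3-one | CC(=[N+]=[N-])C(=O)C[C@@](O[Si](CC)(CC)CC)(C(C)C)c1ccc(C)cc1OC | intermediate
15 | norcaradiene: cyclopropane C1–C5–C10 fused to the cyclopentanone (C1–C5) and to the 6-methoxy-8-methylcyclohexa-6,8-diene ring, C1 methyl on the diene side | COC1=CC(C)=C[C@@H]2[C@@]3(C)C(=O)C[C@@](O[Si](CC)(CC)CC)(C(C)C)[C@@]123 | intermediate
16 | 6-methoxy-4β-(triethylsilyloxy)dauca-5,7,9-trien-2-one (C1 methyl and C4 oxygen cis) | CC1=CC(OC)=C2[C@](O[Si](CC)(CC)CC)(C(C)C)CC(=O)[C@]2(C)C=C1 | intermediate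
17 | 6-methoxy-4β-(triethylsilyloxy)dauca-5,7,9-trien-2-ol (C2 epimer mixture, centre removed in step 9) | CC1=CC(OC)=C2[C@](O[Si](CC)(CC)CC)(C(C)C)CC(O)[C@]2(C)C=C1 | intermediate
18 | sodium O-[6-methoxy-4β-(triethylsilyloxy)dauca-5,7,9-trien-2-yl] dithiocarbonate | CC1=CC(OC)=C2[C@](O[Si](CC)(CC)CC)(C(C)C)CC(OC(=S)[S-])[C@]2(C)C=C1.[Na+] | intermediate
19 | O-[6-methoxy-4β-(triethylsilyloxy)dauca-5,7,9-trien-2-yl] S-methyl dithiocarbonate | CC1=CC(OC)=C2[C@](O[Si](CC)(CC)CC)(C(C)C)CC(OC(=S)SC)[C@]2(C)C=C1 | intermediate
20 | 6-methoxy-4β-(triethylsilyloxy)dauca-5,7,9-triene | CC1=CC(OC)=C2[C@](O[Si](CC)(CC)CC)(C(C)C)CC[C@]2(C)C=C1 | intermediate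
21 | 4β-(triethylsilyloxy)-5αH-dauca-7,9-dien-6-one (trans-fused) | O=C1C=C(C)C=C[C@@]2(C)CC[C@@](O[Si](CC)(CC)CC)(C(C)C)[C@H]12 | intermediate
22 | 9α,10α-epoxy-4β-(triethylsilyloxy)-5αH-dauc-7-en-6-one | O=C1C=C(C)[C@H]3O[C@H]3[C@@]2(C)CC[C@@](O[Si](CC)(CC)CC)(C(C)C)[C@H]12 | intermediate
23 | 10α-hydroxy-4β-(triethylsilyloxy)-5αH-dauc-8-en-6-one | O=C1CC(C)=C[C@@H](O)[C@@]2(C)CC[C@@](O[Si](CC)(CC)CC)(C(C)C)[C@H]12 | intermediate
24 | 10α-acetoxy-4β-(triethylsilyloxy)-5αH-dauc-8-en-6-one | O=C1CC(C)=C[C@@H](OC(C)=O)[C@@]2(C)CC[C@@](O[Si](CC)(CC)CC)(C(C)C)[C@H]12 | intermediate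
25 | 10α-acetoxy-4β-hydroxy-5αH-dauc-8-en-6-one | O=C1CC(C)=C[C@@H](OC(C)=O)[C@@]2(C)CC[C@@](O)(C(C)C)[C@H]12 | intermediate
26 | tetramethylammonium diacetoxy(hydrido)borate bound through O4 of 25 | O=C1CC(C)=C[C@@H](OC(C)=O)[C@@]2(C)CC[C@@](O[BH-](OC(C)=O)OC(C)=O)(C(C)C)[C@H]12.C[N+](C)(C)C | intermediate
27 | 10α-acetoxy-5αH-dauc-8-ene-4β,6α-diol | O[C@H]1CC(C)=C[C@@H](OC(C)=O)[C@@]2(C)CC[C@@](O)(C(C)C)[C@H]12 | intermediate
28 | 4-methoxybenzoyl chloride | COc1ccc(C(Cl)=O)cc1 | starting material
29 | 10α-acetoxy-4β-hydroxy-6α-(4-methoxybenzoyloxy)-5αH-dauc-8-ene (CNP0256979.2) | COc1ccc(C(=O)O[C@H]2CC(C)=C[C@@H](OC(C)=O)[C@@]3(C)CC[C@@](O)(C(C)C)[C@H]23)cc1 | target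

**Step count and risks**

Total steps: 16. Longest linear sequence: 16 steps (1 → 29); building blocks 2, 6 and 28 enter directly.

The three steps most likely to fail:

1. Step 6 (Buchner reaction). Hydrogen may migrate from the methyl group to the carbene carbon before the arene is reached, giving a vinyl ketone. The carbene may also add to the other arene face, giving the C1 epimer, or be diverted to C–H insertion at the isopropyl methine. The fallback sets out from acid 12 and removes the methyl group from the carbene. Mixed anhydride 13 is treated with diazomethane in place of diazoethane to give (4R)-1-diazo-4-(2-methoxy-4-methylphenyl)-5-methyl-4-(triethylsilyloxy)hexan-2-one F1, a standard Buchner substrate with no migratable hydrogen. Rh2(OAc)4 in CH2Cl2 then gives 6-methoxy-8-methyl-4-(propan-2-yl)-4β-(triethylsilyloxy)bicyclo[5.3.0]deca-5,7,9-trien-2-one F2, whose C1–H is α to the ketone and doubly allylic. Deprotonation with KHMDS at −78 °C and α-alkylation of the enolate with MeI, anti to the C4 isopropyl group, installs the C1 methyl. The face chosen in the cycloaddition then no longer matters, and the route is rejoined at ketone 16.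

2. Step 2 (asymmetric allylboration). Both ketone substituents (ortho-substituted aryl, isopropyl) are bulky, so face discrimination by the catalyst may be poor and allyl transfer slow. The fallback sets out from ketone 5 and replaces asymmetric catalysis by resolution. A Reformatsky reaction (ethyl bromoacetate, Zn, THF) gives racemic ethyl 3-hydroxy-3-(2-methoxy-4-methylphenyl)-4-methylpentanoate F3, and LiOH in THF/H2O gives racemic 3-hydroxy-3-(2-methoxy-4-methylphenyl)-4-methylpentanoic acid F4. Crystallisation of its salt with 1-phenylethylamine of the required handedness (or with cinchonine or cinchonidine, whichever deposits the 3R acid) and acidification gives (3R)-3-hydroxy-3-(2-methoxy-4-methylphenyl)-4-methylpentanoic acid F5. Silylation with excess TESOTf/2,6-lutidine, with cleavage of the silyl ester by K2CO3/MeOH on work-up, rejoins the route at acid 12; steps 3 and 4 are then not needed.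

3. Step 9 (radical deoxygenation). The C2 radical sits next to a quaternary carbon that carries a conjugated triene, so 3-exo closure onto C10 with 1,2-vinyl shift, or addition of the stannyl radical to the triene, may compete with hydrogen transfer. The fallback sets out from ketone 16 and avoids a C2 radical altogether. Hydrazine hydrate in ethanol at 80 °C gives 6-methoxy-4β-(triethylsilyloxy)dauca-5,7,9-trien-2-one hydrazone F6. KOt-Bu in DMSO at room temperature (Wolff–Kishner reduction, Cram modification) then reduces C2 through a diazenyl anion and rejoins the route at triene 20; steps 7 and 8 are then not needed.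

**Further compounds**

F1 | step 6 | (4R)-1-diazo-4-(2-methoxy-4-methylphenyl)-5-methyl-4-(triethylsilyloxy)hexan-2-one | [N-]=[N+]=CC(=O)C[C@@](O[Si](CC)(CC)CC)(C(C)C)c1ccc(C)cc1OC
F2 | step 6 | 6-methoxy-8-methyl-4-(propan-2-yl)-4β-(triethylsilyloxy)bicyclo[5.3.0]deca-5,7,9-trien-2-one (daucane numbering, C1 epimers) | CC1=CC(OC)=C2[C@](O[Si](CC)(CC)CC)(C(C)C)CC(=O)C2C=C1
F3 | step 2 | ethyl 3-hydroxy-3-(2-methoxy-4-methylphenyl)-4-methylpentanoate (racemic) | CCOC(=O)CC(O)(C(C)C)c1ccc(C)cc1OC
F4 | step 2 | 3-hydroxy-3-(2-methoxy-4-methylphenyl)-4-methylpentanoic acid (racemic) | OC(=O)CC(O)(C(C)C)c1ccc(C)cc1OC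
F5 | step 2 | (3R)-3-hydroxy-3-(2-methoxy-4-methylphenyl)-4-methylpentanoic acid | OC(=O)C[C@@](O)(C(C)C)c1ccc(C)cc1OC
F6 | step 9 | 6-methoxy-4β-(triethylsilyloxy)dauca-5,7,9-trien-2-one hydrazone | CC1=CC(OC)=C2[C@](O[Si](CC)(CC)CC)(C(C)C)CC(=NN)[C@]2(C)C=C1
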